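**Plan**
1. Retrosynthesis: the 2,3-dimethoxy-5-methylbenzoquinone ring is masked as its hydroquinone dimethyl ether (a tetramethoxytoluene ring). The 40-carbon chain is then cut at the C(sp2)–CH2 bond between the methyl-bearing carbon of alkene 7 (alkenes counted from the ring) and the CH2CH2 link that leads to alkene 8.
2. Event: a Zweifel-type 1,2-shift from boron to carbon joins a (Z)-alkenyl iodide (ring plus six and a half isoprene units) to a C16 homoallylic pinacol boronic ester. It rebuilds that alkene as E in the same flask.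
3. Enabling feature: alkene 7 is CH2–CH=C(CH3)–CH2CH2. One sp2 carbon bears only H and CH2, so it can come from an aldehyde by a Z-selective 1-iodoethylidene Wittig reaction. The other bears CH3 and an unbranched primary CH2, a good migrating group on boron, and anti migration plus anti B/I elimination turns the easily made Z into the wanted E.
4. Further cuts, ring half: C=C (Wittig), CH2–CH2 (aza-enolate plus allylic bromide), CH2–CH2 between units 3 and 4 (allyl sulfone alkylation, then desulfonylation), aryl–CH2 (arylcopper plus farnesyl bromide). Tail half: C–B, CH–CH2 (alanate plus ethylene oxide), C–CH3 (carboalumination), CH2–CH2 (propargylation of citronellyl bromide).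
5. Forward order: no ring is built, and the bought benzene ring is oxidised to the quinone last. The chain grows as ring + C15, + C15, + C2, + C2, then + C16.
6. Stereochemistry: alkenes 1, 2, 4 and 5 are bought with farnesyl bromide, 3 and 6 follow the E-rule of SeO2 oxidation, 8 comes from syn carboalumination and 7 from the key step. The (S) centre is the unchanged centre of (R)-citronellyl bromide.

Key step: step 17

Assumption: 2,3,4,5-tetramethoxytoluene, (2E,6E)-farnesyl bromide and (R)-citronellyl bromide are taken as commercial, isomerically pure materials. The (S) descriptor of the target and the (R) descriptor of citronellyl bromide describe the same spatial arrangement, because only the CIP ranking of the two chain arms changes.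

**Step 1**
Reactants: 1 2,3,4,5-tetramethoxytoluene; 2 (2E,6E)-farnesyl bromide
Product: 5 1-[(2E,6E)-3,7,11-trimethyldodeca-2,6,10-trienyl]-2,3,4,5-tetramethoxy-6-methylbenzene, via aryllithium 3 (not isolated), via arylcopper 4 (not isolated)
Conditions: n-BuLi, TMEDA, hexane, 0 °C to rt; CuBr·SMe2, THF, −40 °C; 2, −78 °C to 0 °C
Reagents that add atoms: none
Why: Directed ortho-lithiation can only take the single ring C–H next to OMe, and the derived arylcopper should displace the primary allylic bromide at its unsubstituted terminus (SN2-type arylcopper allylation), so the 2E and 6E alkenes are carried over unchanged.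

**Step 2**
Reactants: 5 farnesyl arene
Product: 6 (2E,6E,10E)-2,6,10-trimethyl-12-(2,3,4,5-tetramethoxy-6-methylphenyl)dodeca-2,6,10-trien-1-ol
Conditions: SeO2 (cat.), t-BuOOH, salicylic acid (cat.), CH2Cl2, 0 °C, run to partial conversion, unreacted 5 recycled
Reagents that add atoms: selenium dioxide, O=[Se]=O (hands over the O); tert-butyl hydroperoxide, CC(C)(C)OO (restores SeO2, final source of the O)
Why: Riley allylic oxidation (ene reaction, then [2,3]-sigmatropic shift) should prefer the terminal, least hindered trisubstituted alkene and there the methyl group trans to the chain, which sets the E geometry of alkene 3.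

**Step 3**
Reactants: 6 allylic alcohol
Product: 7 1-[(2E,6E,10E)-12-bromo-3,7,11-trimethyldodeca-2,6,10-trienyl]-2,3,4,5-tetramethoxy-6-methylbenzene
Conditions: CBr4, PPh3, CH2Cl2, −20 °C to 0 °C
Reagents that add atoms: tetrabromomethane, BrC(Br)(Br)Br
Why: Appel reaction: bromide displaces the oxyphosphonium group of a primary allylic alcohol by SN2 under neutral conditions, so no allylic shift or loss of E geometry is expected and the aryl ethers are untouched.

**Step 4**
Reactants: 2 (2E,6E)-farnesyl bromide
Product: 8 (2E,6E)-farnesyl phenyl sulfone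
Conditions: PhSO2Na, DMF, rt
Reagents that add atoms: sodium benzenesulfinate, [Na+].[O-]S(=O)c1ccccc1
Why: SN2 S-alkylation of the soft sulfinate anion by the primary allylic bromide gives the allylic sulfone, whose sulfonyl group is the carbanion-stabilising helper for step 7.

**Step 5**
Reactants: 8 farnesyl phenyl sulfone
Product: 9 (2E,6E,10E)-2,6,10-trimethyl-12-(phenylsulfonyl)dodeca-2,6,10-trien-1-ol
Conditions: SeO2 (cat.), t-BuOOH, salicylic acid (cat.), CH2Cl2, 0 °C, run to partial conversion, unreacted 8 recycled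
Reagents that add atoms: selenium dioxide, O=[Se]=O (hands over the O); tert-butyl hydroperoxide, CC(C)(C)OO (restores SeO2, final source of the O)
Why: Riley allylic oxidation as in step 2, helped here by the sulfonyl group, which deactivates the nearest alkene, so the terminal methyl group trans to the chain should react first and set the E geometry of alkene 6.

**Step 6**
Reactants: 9 hydroxy sulfone
Product: 10 tert-butyldimethylsilyl ether of 9
Conditions: TBSCl, imidazole, CH2Cl2, 0 °C to rt
Reagents that add atoms: tert-butyldimethylsilyl chloride, CC(C)(C)[Si](C)(C)Cl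
Why: Standard imidazole-promoted silylation of a primary alcohol; the silyl ether removes the acidic OH before step 7 and is no leaving group for palladium in step 8.

**Step 7**
Reactants: 10 silyloxy sulfone; 7 allylic bromide
Product: 12 all-E hexaprenyl arene that carries PhSO2 on C1 of unit 4 (racemic there) and OTBS on the terminal CH2, via α-lithio sulfone 11 (not isolated)
Conditions: n-BuLi, THF–DMPU, −78 °C; 7, −78 °C to −20 °C
Reagents that add atoms: none
Why: Alkylation of a sulfonyl-stabilised allyl anion at its α-carbon by a primary allylic bromide (Biellmann-type head-to-tail coupling) joins units 3 and 4 without touching any alkene; the sulfonyl-bearing carbon forms as a racemate and becomes a CH2 group again in step 8.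

**Step 8**
Reactants: 12 C30 sulfone
Product: 13 tert-butyldimethylsilyl ether of (2E,6E,10E,14E,18E,22E)-2,6,10,14,18,22-hexamethyl-24-(2,3,4,5-tetramethoxy-6-methylphenyl)tetracosa-2,6,10,14,18,22-hexaen-1-ol
Conditions: PdCl2(dppp) (cat.), LiBHEt3, THF, 0 °C
Reagents that add atoms: none
Why: Palladium-catalysed reductive desulfonylation: zerovalent palladium formed in the flask ionises the allylic C–S bond to a π-allyl complex and hydride is delivered to the less substituted terminus, which keeps alkene 4 trisubstituted and E, while the allylic silyl ether does not ionise.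

**Step 9**
Reactants: 13 silyl ether
Product: 14 (2E,6E,10E,14E,18E,22E)-2,6,10,14,18,22-hexamethyl-24-(2,3,4,5-tetramethoxy-6-methylphenyl)tetracosa-2,6,10,14,18,22-hexaen-1-ol
Conditions: Bu4NF, THF, 0 °C to rt
Reagents that add atoms: none
Why: Fluoride-driven cleavage of the Si–O bond (silyl ether deprotection) is orthogonal to the polyene and to the aryl methyl ethers.

**Step 10**
Reactants: 14 allylic alcohol
Product: 15 1-[(2E,6E,10E,14E,18E,22E)-24-bromo-3,7,11,15,19,23-hexamethyltetracosa-2,6,10,14,18,22-hexaenyl]-2,3,4,5-tetramethoxy-6-methylbenzene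
Conditions: CBr4, PPh3, CH2Cl2, −20 °C to 0 °C, used at once
Reagents that add atoms: tetrabromomethane, BrC(Br)(Br)Br
Why: Appel reaction as in step 3, an SN2 displacement on a primary allylic oxyphosphonium salt under neutral conditions that should keep position and geometry of alkene 6.

**Step 11**
Reactants: 15 allylic bromide
Product: 17 (4E,8E,12E,16E,20E,24E)-4,8,12,16,20,24-hexamethyl-26-(2,3,4,5-tetramethoxy-6-methylphenyl)hexacosa-4,8,12,16,20,24-hexaenal, via N-tert-butyl aldimine 16 (not isolated)
Conditions: MeCH=N-t-Bu, LiN(i-Pr)2, THF, −78 °C to 0 °C; 15, −78 °C to 0 °C; aq. AcOH–NaOAc buffer, rt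
Reagents that add atoms: N-tert-butylethanimine, CC=NC(C)(C)C; water, O
Why: Stork metalloenamine alkylation: the lithiated acetaldimine is an acetaldehyde enolate equivalent that does not self-condense and attacks the primary allylic bromide by SN2, and mild aqueous acid then hydrolyses the aldimine without moving the γ,δ-alkene.

**Step 12**
Reactants: 17 aldehyde
Product: 18 1-[(2E,6E,10E,14E,18E,22E,26Z)-27-iodo-3,7,11,15,19,23-hexamethyloctacosa-2,6,10,14,18,22,26-heptaenyl]-2,3,4,5-tetramethoxy-6-methylbenzene
Conditions: [Ph3PEt]I, n-BuLi, THF, 0 °C; I2, −78 °C; NaN(SiMe3)2, −20 °C; 17, −78 °C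
Reagents that add atoms: ethyltriphenylphosphonium iodide, CC[P+](c1ccccc1)(c1ccccc1)c1ccccc1.[I-]; iodine, [I][I]
Why: Wittig olefination with the non-stabilised 1-iodoethylidene ylide (methyl variant of the Stork–Zhao olefination) runs under kinetic control and should place iodine cis to the chain, which is the Z geometry that the key step inverts.

**Step 13**
Reactants: 19 (R)-citronellyl bromide
Product: 21 (6S)-6,10-dimethylundec-9-en-1-yne, via silylalkyne 20 (not isolated)
Conditions: MeC≡CSiMe3, n-BuLi, THF, −78 °C to −20 °C; 19, DMPU, −78 °C to rt; then Bu4NF, THF, rt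
Reagents that add atoms: 1-(trimethylsilyl)propyne, CC#C[Si](C)(C)C
Why: The silyl group blocks the acetylenic end, so the propargyllithium reagent is alkylated at its CH2 end by the primary bromide (SN2 propargylation) and fluoride then frees the terminal alkyne; the stereocentre takes no part and is carried over from 19.

**Step 14**
Reactants: 21 terminal alkyne
Product: 24 (3E,8S)-4,8,12-trimethyltrideca-3,11-dien-1-ol, via alkenylalane 22 (not isolated), via lithium alanate 23 (not isolated)
Conditions: AlMe3, Cp2ZrCl2 (cat.), CH2Cl2, 0 °C to rt; volatiles removed; n-BuLi, hexane–THF, −78 °C to 0 °C; ethylene oxide, THF, 0 °C; aq. work-up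
Reagents that add atoms: trimethylaluminium, C[Al](C)C; ethylene oxide, C1CO1
Why: Negishi zirconium-catalysed carboalumination adds CH3 and Al syn across the terminal alkyne with Al on the terminal carbon, which sets alkene 8 as E, and the more nucleophilic alanate opens the strained epoxide with retention of that geometry, the trisubstituted alkene being inert.

**Step 15**
Reactants: 24 homoallylic alcohol
Product: 25 (3E,8S)-1-iodo-4,8,12-trimethyltrideca-3,11-diene
Conditions: I2, PPh3, imidazole, CH2Cl2, 0 °C
Reagents that add atoms: iodine, [I][I]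
Why: Appel-type iodination: iodide displaces the oxyphosphonium group of a primary alcohol by SN2 under nearly neutral conditions that leave both alkenes and the stereocentre alone.

**Step 16**
Reactants: 25 homoallylic iodide
Product: 28 2-[(3E,8S)-4,8,12-trimethyltrideca-3,11-dienyl]-4,4,5,5-tetramethyl-1,3,2-dioxaborolane, via alkyllithium 26 (not isolated), via isopropoxyborate 27 (not isolated)
Conditions: t-BuLi (2 equiv), Et2O–pentane, −78 °C; i-PrOBpin, −78 °C to rt; aq. NH4Cl
Reagents that add atoms: 2-isopropoxy-4,4,5,5-tetramethyl-1,3,2-dioxaborolane, CC(C)OB1OC(C)(C)C(C)(C)O1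
Why: Iodine–lithium exchange of a primary iodide followed by trapping with an alkoxyboronic ester is the standard borylation of an alkyllithium; the homoallyllithium has no favourable cyclisation path and both alkenes are inert.

**Step 17**
Reactants: 18 (Z)-alkenyl iodide; 28 homoallylic boronic ester
Product: 32 1-[(2E,6E,10E,14E,18E,22E,26E,30E,35S)-3,7,11,15,19,23,27,31,35,39-decamethyltetraconta-2,6,10,14,18,22,26,30,38-nonaenyl]-2,3,4,5-tetramethoxy-6-methylbenzene, via alkenyllithium 29 (not isolated), via boronate complex 30 (not isolated), via β-iodoboronic ester 31 (not isolated)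
Conditions: 18, t-BuLi (2 equiv), THF–Et2O, −78 °C; 28, −78 °C; I2, THF, −78 °C; NaOMe, MeOH, −78 °C to rt
Reagents that add atoms: none
Why: Iodine–lithium exchange with retention gives the Z-alkenyllithium 29, which adds to the vacant boron orbital of 28 to give the tetracoordinate boronate 30; I2 then attacks its electron-rich alkenyl π bond, and the primary CH2 group migrates from boron to the methyl-bearing carbon anti to the opening iodonium bridge, which forms the new C–C bond in 31. Methoxide next binds to boron and triggers anti elimination of boron and iodine, so the two anti events together invert the alkene and the Z-iodide should deliver alkene 7 as E. The closest known reaction type is the Zweifel olefination of alkenyllithium and pinacol boronic ester pairs, which is established for primary alkyl migrating groups and for stereodefined trisubstituted alkenes. No ring is closed and no lasting stereocentre is made: the two sp3 carbons of 31 arise on both alkene faces, but each face gives the same relative arrangement and hence the same E-alkene, so the controlling element is the geometry fixed in step 12, and the remote (S) centre is not involved. The step needs attack of I2 on one of nine alkenes, secured by the negative charge of the boronate, which makes that π bond far more nucleophilic than the neutral trisubstituted alkenes and the fully substituted ring, and it needs carbon rather than oxygen migration, secured by the poor migratory aptitude of the pinacol oxygens. Configurational stability of 29 is secured by working at −78 °C with an α-alkyl-substituted alkenyllithium.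

**Step 18**
Reactants: 32 ubiquinol-type tetramethyl ether
Product: 33 target, 2-[(2E,6E,10E,14E,18E,22E,26E,30E,35S)-3,7,11,15,19,23,27,31,35,39-decamethyltetraconta-2,6,10,14,18,22,26,30,38-nonaenyl]-5,6-dimethoxy-3-methylcyclohexa-2,5-diene-1,4-dione
Conditions: (NH4)2Ce(NO3)6, MeCN–CH2Cl2–H2O, 0 °C
Reagents that add atoms: water, O
Why: Oxidative demethylation of a hydroquinone dimethyl ether by tetravalent cerium: two one-electron oxidations with attack of water at the two para ring carbons that flank methyl and chain release methanol and give the para-quinone, a reaction type known to spare the isolated alkenes of polyprenyl ubiquinol ethers.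

**Compound list**
1 | 2,3,4,5-tetramethoxytoluene | COc1c(OC)c(OC)cc(C)c1OC | starting material
2 | (2E,6E)-farnesyl bromide, (2E,6E)-1-bromo-3,7,11-trimethyldodeca-2,6,10-triene | BrC/C=C(\C)CC/C=C(\C)CCC=C(C)C | starting material
3 | (2,3,4,5-tetramethoxy-6-methylphenyl)lithium, formed in the flask | COc1c(OC)c(OC)c([Li])c(C)c1OC | intermediate
4 | (2,3,4,5-tetramethoxy-6-methylphenyl)copper, formed in the flask | COc1c(OC)c(OC)c([Cu])c(C)c1OC | intermediate
5 | 1-[(2E,6E)-3,7,11-trimethyldodeca-2,6,10-trienyl]-2,3,4,5-tetramethoxy-6-methylbenzene | COc1c(OC)c(OC)c(C/C=C(\C)CC/C=C(\C)CCC=C(C)C)c(C)c1OC | intermediate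
6 | (2E,6E,10E)-2,6,10-trimethyl-12-(2,3,4,5-tetramethoxy-6-methylphenyl)dodeca-2,6,10-trien-1-ol | COc1c(OC)c(OC)c(C/C=C(\C)CC/C=C(\C)CC/C=C(\C)CO)c(C)c1OC | intermediate
7 | 1-[(2E,6E,10E)-12-bromo-3,7,11-trimethyldodeca-2,6,10-trienyl]-2,3,4,5-tetramethoxy-6-methylbenzene | COc1c(OC)c(OC)c(C/C=C(\C)CC/C=C(\C)CC/C=C(\C)CBr)c(C)c1OC | intermediate
8 | (2E,6E)-farnesyl phenyl sulfone | O=S(=O)(C/C=C(\C)CC/C=C(\C)CCC=C(C)C)c1ccccc1 | intermediate
9 | (2E,6E,10E)-2,6,10-trimethyl-12-(phenylsulfonyl)dodeca-2,6,10-trien-1-ol | O=S(=O)(C/C=C(\C)CC/C=C(\C)CC/C=C(\C)CO)c1ccccc1 | intermediate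
10 | tert-butyldimethylsilyl ether of 9 | O=S(=O)(C/C=C(\C)CC/C=C(\C)CC/C=C(\C)CO[Si](C)(C)C(C)(C)C)c1ccccc1 | intermediate
11 | α-lithio derivative of 10 (Li on the sulfonyl-bearing carbon), formed in the flask | [Li]C(/C=C(\C)CC/C=C(\C)CC/C=C(\C)CO[Si](C)(C)C(C)(C)C)S(=O)(=O)c1ccccc1 | intermediate
12 | all-E hexaprenyl arene with PhSO2 on C1 of unit 4 (racemic at that carbon) and OTBS on the terminal CH2 | COc1c(OC)c(OC)c(C/C=C(\C)CC/C=C(\C)CC/C=C(\C)CC(/C=C(\C)CC/C=C(\C)CC/C=C(\C)CO[Si](C)(C)C(C)(C)C)S(=O)(=O)c2ccccc2)c(C)c1OC | intermediate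
13 | tert-butyldimethylsilyl ether of 14 | COc1c(OC)c(OC)c(C/C=C(\C)CC/C=C(\C)CC/C=C(\C)CC/C=C(\C)CC/C=C(\C)CC/C=C(\C)CO[Si](C)(C)C(C)(C)C)c(C)c1OC | intermediate
14 | (2E,6E,10E,14E,18E,22E)-2,6,10,14,18,22-hexamethyl-24-(2,3,4,5-tetramethoxy-6-methylphenyl)tetracosa-2,6,10,14,18,22-hexaen-1-ol | COc1c(OC)c(OC)c(C/C=C(\C)CC/C=C(\C)CC/C=C(\C)CC/C=C(\C)CC/C=C(\C)CC/C=C(\C)CO)c(C)c1OC | intermediate
15 | 1-[(2E,6E,10E,14E,18E,22E)-24-bromo-3,7,11,15,19,23-hexamethyltetracosa-2,6,10,14,18,22-hexaenyl]-2,3,4,5-tetramethoxy-6-methylbenzene | COc1c(OC)c(OC)c(C/C=C(\C)CC/C=C(\C)CC/C=C(\C)CC/C=C(\C)CC/C=C(\C)CC/C=C(\C)CBr)c(C)c1OC | intermediate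
16 | (E)-N-tert-butyl aldimine of 17, formed in the flask | COc1c(OC)c(OC)c(C/C=C(\C)CC/C=C(\C)CC/C=C(\C)CC/C=C(\C)CC/C=C(\C)CC/C=C(\C)CC/C=N/C(C)(C)C)c(C)c1OC | intermediate
17 | (4E,8E,12E,16E,20E,24E)-4,8,12,16,20,24-hexamethyl-26-(2,3,4,5-tetramethoxy-6-methylphenyl)hexacosa-4,8,12,16,20,24-hexaenal | COc1c(OC)c(OC)c(C/C=C(\C)CC/C=C(\C)CC/C=C(\C)CC/C=C(\C)CC/C=C(\C)CC/C=C(\C)CCC=O)c(C)c1OC | intermediate
18 | 1-[(2E,6E,10E,14E,18E,22E,26Z)-27-iodo-3,7,11,15,19,23-hexamethyloctacosa-2,6,10,14,18,22,26-heptaenyl]-2,3,4,5-tetramethoxy-6-methylbenzene (iodine cis to the chain) | COc1c(OC)c(OC)c(C/C=C(\C)CC/C=C(\C)CC/C=C(\C)CC/C=C(\C)CC/C=C(\C)CC/C=C(\C)CC/C=C(/C)I)c(C)c1OC | intermediate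
19 | (R)-citronellyl bromide, (6R)-8-bromo-2,6-dimethyloct-2-ene | BrCC[C@H](C)CCC=C(C)C | starting material
20 | [(6S)-6,10-dimethylundec-9-en-1-ynyl]trimethylsilane, formed in the flask | C[Si](C)(C)C#CCCC[C@H](C)CCC=C(C)C | intermediate
21 | (6S)-6,10-dimethylundec-9-en-1-yne | C#CCCC[C@H](C)CCC=C(C)C | intermediate
22 | dimethyl[(1E,6S)-2,6,10-trimethylundeca-1,9-dienyl]alane (CH3 cis to Al), formed in the flask | C[Al](C)/C=C(\C)CCC[C@H](C)CCC=C(C)C | intermediate
23 | lithium butyldimethyl[(1E,6S)-2,6,10-trimethylundeca-1,9-dienyl]alanate, formed in the flask | [Li+].CCCC[Al-](C)(C)/C=C(\C)CCC[C@H](C)CCC=C(C)C | intermediate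
24 | (3E,8S)-4,8,12-trimethyltrideca-3,11-dien-1-ol | OCC/C=C(\C)CCC[C@H](C)CCC=C(C)C | intermediate
25 | (3E,8S)-1-iodo-4,8,12-trimethyltrideca-3,11-diene | ICC/C=C(\C)CCC[C@H](C)CCC=C(C)C | intermediate
26 | [(3E,8S)-4,8,12-trimethyltrideca-3,11-dienyl]lithium, formed in the flask | [Li]CC/C=C(\C)CCC[C@H](C)CCC=C(C)C | intermediate
27 | lithium isopropoxy(pinacolato)[(3E,8S)-4,8,12-trimethyltrideca-3,11-dienyl]borate, formed in the flask | [Li+].CC(C)O[B-]1(CC/C=C(\C)CCC[C@H](C)CCC=C(C)C)OC(C)(C)C(C)(C)O1 | intermediate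
28 | 2-[(3E,8S)-4,8,12-trimethyltrideca-3,11-dienyl]-4,4,5,5-tetramethyl-1,3,2-dioxaborolane | CC1(C)OB(CC/C=C(\C)CCC[C@H](C)CCC=C(C)C)OC1(C)C | intermediate
29 | alkenyllithium from 18 (Li in place of I, cis to the chain), formed in the flask | COc1c(OC)c(OC)c(C/C=C(\C)CC/C=C(\C)CC/C=C(\C)CC/C=C(\C)CC/C=C(\C)CC/C=C(\C)CC/C=C(/C)[Li])c(C)c1OC | intermediate
30 | lithium alkenyl(alkyl)(pinacolato)borate from 29 and 28 (boron cis to the ring-side chain), formed in the flask | [Li+].COc1c(OC)c(OC)c(C/C=C(\C)CC/C=C(\C)CC/C=C(\C)CC/C=C(\C)CC/C=C(\C)CC/C=C(\C)CC/C=C(/C)[B-]2(CC/C=C(\C)CCC[C@H](C)CCC=C(C)C)OC(C)(C)C(C)(C)O2)c(C)c1OC | intermediate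
31 | β-iodoboronic ester from anti addition of I and the migrating CH2 across the Z-alkene (drawn for attack on one face; the other face gives the mirror arrangement at these two carbons), formed in the flask | COc1c(OC)c(OC)c(C/C=C(\C)CC/C=C(\C)CC/C=C(\C)CC/C=C(\C)CC/C=C(\C)CC/C=C(\C)CC[C@H](I)[C@](C)(B2OC(C)(C)C(C)(C)O2)CC/C=C(\C)CCC[C@H](C)CCC=C(C)C)c(C)c1OC | intermediate
32 | 1-[(2E,6E,10E,14E,18E,22E,26E,30E,35S)-3,7,11,15,19,23,27,31,35,39-decamethyltetraconta-2,6,10,14,18,22,26,30,38-nonaenyl]-2,3,4,5-tetramethoxy-6-methylbenzene | COc1c(OC)c(OC)c(C/C=C(\C)CC/C=C(\C)CC/C=C(\C)CC/C=C(\C)CC/C=C(\C)CC/C=C(\C)CC/C=C(\C)CC/C=C(\C)CCC[C@H](C)CCC=C(C)C)c(C)c1OC | intermediate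
33 | 2-[(2E,6E,10E,14E,18E,22E,26E,30E,35S)-3,7,11,15,19,23,27,31,35,39-decamethyltetraconta-2,6,10,14,18,22,26,30,38-nonaenyl]-5,6-dimethoxy-3-methylcyclohexa-2,5-diene-1,4-dione | COC1=C(OC)C(=O)C(C/C=C(\C)CC/C=C(\C)CC/C=C(\C)CC/C=C(\C)CC/C=C(\C)CC/C=C(\C)CC/C=C(\C)CC/C=C(\C)CCC[C@H](C)CCC=C(C)C)=C(C)C1=O | target

Total step count: 18.
Longest linear sequence: 11 steps (1, 2, 3, 7, 8, 9, 10, 11, 12, 17, 18). The branch 4, 5, 6 is equally long up to step 7.

**Steps most likely to fail**

Risk 1, step 17. The hindered α-methyl alkenyllithium may be captured incompletely by the boronic ester. Geometry may also leak through isomerisation of the alkenyllithium or a competing syn elimination. The fallback replaces the stereoinvertive boronate route by a stereoretentive cross-coupling; it sets out from aldehyde 17 and alkyllithium 26 and comes back at 32.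
- Aldehyde 17 is homologated with dimethyl (1-diazo-2-oxopropyl)phosphonate and K2CO3 in MeOH (Ohira–Bestmann reaction) to the terminal alkyne F1.
- Deprotonation with n-BuLi and methylation with MeI give the methyl alkyne F2.
- Hydrozirconation with excess Cp2Zr(H)Cl under equilibrating conditions places zirconium on the methyl-bearing carbon in the alkenylzirconocene F3, and I2 turns it into the (E)-alkenyl iodide F4.
- Alkyllithium 26 is transmetalated with ZnBr2 to the alkylzinc bromide F5.
- Negishi coupling of F4 with F5 under PdCl2(dppf) forms the same bond with retention and gives 32.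

Risk 2, step 12. The iodo ylide may decay before it meets the aldehyde, so that plain ethylidenation competes, and the Z preference may erode. The fallback sets out from aldehyde 17 and comes back at alkenyllithium 29.
- Ramirez olefination (CBr4, PPh3) gives the 1,1-dibromoalkene F6.
- A trans-selective Negishi monomethylation (Me2Zn, PdCl2(DPEphos)) replaces only the bromine trans to the chain and gives the (Z)-2-bromoalkene F7.
- Bromine–lithium exchange of F7 with t-BuLi at −78 °C gives 29.

Risk 3, step 2. Site selectivity among the three trisubstituted alkenes may be poor, and oxidation may run on past the alcohol stage. The fallback rebuilds the terminal alkene instead of oxidising a C–H bond; it sets out from 5 and comes back at 6.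
- Terminal-selective bromohydrin formation with NBS in aqueous THF gives the racemic bromohydrin F8.
- K2CO3 in MeOH closes F8 to the terminal epoxide F9.
- H5IO6 cleaves F9 to the trisnor aldehyde F10.
- An E-selective Wittig reaction with the stabilised ylide Ph3P=C(Me)CO2Et gives the (E)-enoate F11.
- Reduction of F11 with i-Bu2AlH gives 6.

**Further compounds**
F1 | step 17 | terminal alkyne from 17 (C≡CH in place of CHO) | COc1c(OC)c(OC)c(C/C=C(\C)CC/C=C(\C)CC/C=C(\C)CC/C=C(\C)CC/C=C(\C)CC/C=C(\C)CCC#C)c(C)c1OC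
F2 | step 17 | methyl alkyne from F1 | COc1c(OC)c(OC)c(C/C=C(\C)CC/C=C(\C)CC/C=C(\C)CC/C=C(\C)CC/C=C(\C)CC/C=C(\C)CCC#CC)c(C)c1OC
F3 | step 17 | alkenylzirconocene chloride from F2 (Zr on the methyl-bearing carbon, trans to the chain) | COc1c(OC)c(OC)c(C/C=C(\C)CC/C=C(\C)CC/C=C(\C)CC/C=C(\C)CC/C=C(\C)CC/C=C(\C)CC/C=C(\C)[Zr](Cl)(C2C=CC=C2)C2C=CC=C2)c(C)c1OC
F4 | step 17 | (26E)-isomer of 18, iodine trans to the chain | COc1c(OC)c(OC)c(C/C=C(\C)CC/C=C(\C)CC/C=C(\C)CC/C=C(\C)CC/C=C(\C)CC/C=C(\C)CC/C=C(\C)I)c(C)c1OC
F5 | step 17 | [(3E,8S)-4,8,12-trimethyltrideca-3,11-dienyl]zinc bromide | Br[Zn]CC/C=C(\C)CCC[C@H](C)CCC=C(C)C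
F6 | step 12 | 1,1-dibromoalkene from 17 | COc1c(OC)c(OC)c(C/C=C(\C)CC/C=C(\C)CC/C=C(\C)CC/C=C(\C)CC/C=C(\C)CC/C=C(\C)CCC=C(Br)Br)c(C)c1OC
F7 | step 12 | (26Z)-27-bromo analogue of 18, bromine cis to the chain | COc1c(OC)c(OC)c(C/C=C(\C)CC/C=C(\C)CC/C=C(\C)CC/C=C(\C)CC/C=C(\C)CC/C=C(\C)CC/C=C(/C)Br)c(C)c1OC
F8 | step 2 | racemic terminal bromohydrin of 5 (10-bromo-11-hydroxy) | COc1c(OC)c(OC)c(C/C=C(\C)CC/C=C(\C)CCC(Br)C(C)(C)O)c(C)c1OC
F9 | step 2 | racemic terminal 10,11-epoxide of 5 | COc1c(OC)c(OC)c(C/C=C(\C)CC/C=C(\C)CCC2OC2(C)C)c(C)c1OC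
F10 | step 2 | (4E,8E)-4,8-dimethyl-10-(2,3,4,5-tetramethoxy-6-methylphenyl)deca-4,8-dienal | COc1c(OC)c(OC)c(C/C=C(\C)CC/C=C(\C)CCC=O)c(C)c1OC
F11 | step 2 | ethyl (2E,6E,10E)-2,6,10-trimethyl-12-(2,3,4,5-tetramethoxy-6-methylphenyl)dodeca-2,6,10-trienoate | COc1c(OC)c(OC)c(C/C=C(\C)CC/C=C(\C)CC/C=C(\C)C(=O)OCC)c(C)c1OC
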